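**Retrosynthetic overview**

1. Feature: ring A is numbered from the carbon bearing the bridging oxygen (OMe on carbon 2, Br on carbons 3 and 5) and ring B from the carbon bearing the hydroxyl (bridging oxygen on carbon 2, Br on carbons 3 and 5). The ring A bromines lie ortho and para to that ring's own methoxy oxygen, but the ring B bromines lie ortho and para to the bridging oxygen and meta to the hydroxyl, against the preference of a free phenol.
2. Last disconnections: the ring B mesylate (hydrolysis) and the ring A O-methyl group (put on in place of an acetate after the key step).
3. Key disconnection: the two C–Br bonds at positions 5 and 3 of ring B, made with Br2/FeBr3 on a ring B aryl mesylate, where the sulfonylated oxygen is silenced and the bridging oxygen alone directs.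
4. Ring A is completed earlier: its free hydroxyl places bromine para and then ortho to itself under mild conditions. That oxygen is then acetylated, not methylated, because the two open ring A positions are ortho or para to the ring A bromines and to the bridging oxygen and only meta to this oxygen, so a methyl ether would leave ring A more reactive than ring B.
5. No ring is formed: both arenes and the hindered diaryl ether bond come from 2,2'-oxydiphenol, and the two rings are told apart only by mono-mesylation.

Key step: step 4

Remark: 2,2'-oxydiphenol 1 is taken to be a purchasable compound.

**Route**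

Step 1
Reactants: 1 2,2'-oxydiphenol; 2 methanesulfonyl chloride
Product: 3 2-(2-hydroxyphenoxy)phenyl methanesulfonate
Conditions: MsCl (0.9 equiv, slow addition), Et3N, CH2Cl2, −20 to 0 °C
Reagents that add atoms: methanesulfonyl chloride, CS(=O)(=O)Cl
Why: Phenol O-sulfonylation with a slight deficit of MsCl at low temperature should stop largely at the mono-mesylate, since the mono-phenoxide of the diol is stabilised by a hydrogen bond from the second hydroxyl; the neutral bis-mesylate is removed by extracting the phenols into base, and diol 1 is separated from 3 by chromatography and recycled.

Step 2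
Reactants: 3 2-(2-hydroxyphenoxy)phenyl methanesulfonate; 4 N-bromosuccinimide
Product: 5 2-(3,5-dibromo-2-hydroxyphenoxy)phenyl methanesulfonate
Conditions: NBS (2.05 equiv), MeCN, 0 °C to rt, dark
Reagents that add atoms: N-bromosuccinimide, O=C1CCC(=O)N1Br
Why: Electrophilic aromatic bromination of a phenol, in which the free ring A hydroxyl, the strongest donor in the molecule, should direct NBS first para and then ortho to itself, while ring B, holding only the shared ether oxygen and a mesylate, should not react without a Lewis acid.

Step 3
Reactants: 5 2-(3,5-dibromo-2-hydroxyphenoxy)phenyl methanesulfonate; 6 acetic anhydride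
Product: 7 2-[2-(acetyloxy)-3,5-dibromophenoxy]phenyl methanesulfonate
Conditions: Ac2O, pyridine, DMAP (cat.), CH2Cl2, rt
Reagents that add atoms: acetic anhydride, CC(=O)OC(C)=O
Why: DMAP-catalysed O-acetylation of the hindered, acidic ring A phenol should be clean, and it puts an electron-withdrawing mask meta to both open ring A positions whose own ortho and para positions are all substituted, so it can neither direct a bromine nor undergo Fries migration.

Step 4
Reactants: 7 2-[2-(acetyloxy)-3,5-dibromophenoxy]phenyl methanesulfonate; 8 bromine
Product: 10 2-[2-(acetyloxy)-3,5-dibromophenoxy]-3,5-dibromophenyl methanesulfonate, via ring B monobromide 9 (not isolated)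
Conditions: Br2 (2.2 equiv), FeBr3 (10 mol %), CH2Cl2, 0 °C to rt, dark; aq NaHSO3 work-up
Reagents that add atoms: bromine, BrBr
Why: FeBr3-polarised Br2 attacks ring B to give an arenium ion that loses a proton as HBr, and this happens twice, first at position 5 and then at position 3 of ring B, so two C–Br bonds and no ring or stereocentre are formed. The closest known reaction type is the Lewis-acid-catalysed para-then-ortho bromination of diaryl ethers, with an aryl sulfonate serving as a non-donating mask of a phenol. Because the lone pairs of the sulfonylated oxygen are drawn towards sulfur, the bridging oxygen is the only effective donor on ring B, so the arenium ions from attack para (position 5) and ortho (position 3) to it are the stabilised ones, whereas positions 4 and 6 of ring B are meta to it. The selectivity required is that ring B takes both bromines before ring A reacts: in 7 the acetate withdraws from the two open ring A positions (4 and 6, both meta to it) about as strongly as the mesylate does from positions 3 and 5 of ring B, position 4 of ring A is flanked by two bromines and position 6 by a bromine and the bridging oxygen, and the acetate has no free ortho or para position to direct to. The first bromination (para to the bridge, unhindered) should be clearly faster than the second (ortho to the bridge and now also meta to the new bromine), so monobromide 9 should build up and the reaction should be followed and stopped when 9 is consumed. The competition in this second bromination between position 3 of ring B and the open positions of ring A is the part that will need tuning of FeBr3 loading, solvent and temperature.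

Step 5
Reactants: 10 2-[2-(acetyloxy)-3,5-dibromophenoxy]-3,5-dibromophenyl methanesulfonate; 11 iodomethane
Product: 13 3,5-dibromo-2-(3,5-dibromo-2-methoxyphenoxy)phenyl methanesulfonate, via free ring A phenol 12 (not isolated)
Conditions: K2CO3, MeOH, 0 °C; concentrate; then MeI, K2CO3, DMF, rt
Reagents that add atoms: iodomethane, CI
Why: Carbonate-mediated transesterification of the aryl acetate, fast because a 2,4-dibromo-6-aryloxyphenoxide is expelled, followed by Williamson O-methylation of that phenoxide in DMF, should leave the aryl mesylate intact, since it is not attacked by carbonate or methanol at or below room temperature.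

Step 6
Reactants: 13 3,5-dibromo-2-(3,5-dibromo-2-methoxyphenoxy)phenyl methanesulfonate
Product: 14 3,5-dibromo-2-(3,5-dibromo-2-methoxyphenoxy)phenol
Conditions: KOH, H2O/1,4-dioxane, 70 °C; then aq HCl
Reagents that add atoms: none
Why: Alkaline hydrolysis of an aryl sulfonate by hydroxide attack at sulfur (S–O cleavage) should release the ring B phenoxide, while the methyl ether, the diaryl ether and the unactivated aryl bromides are inert to KOH at this temperature; water/dioxane is used instead of an alcohol so that no alkyl methanesulfonate able to re-alkylate the phenoxide is formed.

**Compound list**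

1 | 2,2'-oxydiphenol | Oc1ccccc1Oc1ccccc1O | starting material
2 | methanesulfonyl chloride | CS(=O)(=O)Cl | starting material
3 | 2-(2-hydroxyphenoxy)phenyl methanesulfonate | CS(=O)(=O)Oc1ccccc1Oc1ccccc1O | intermediate
4 | N-bromosuccinimide | O=C1CCC(=O)N1Br | starting material
5 | 2-(3,5-dibromo-2-hydroxyphenoxy)phenyl methanesulfonate | CS(=O)(=O)Oc1ccccc1Oc1cc(Br)cc(Br)c1O | intermediate
6 | acetic anhydride | CC(=O)OC(C)=O | starting material
7 | 2-[2-(acetyloxy)-3,5-dibromophenoxy]phenyl methanesulfonate | CC(=O)Oc1c(Br)cc(Br)cc1Oc1ccccc1OS(C)(=O)=O | intermediate
8 | bromine | BrBr | starting material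
9 | 2-[2-(acetyloxy)-3,5-dibromophenoxy]-5-bromophenyl methanesulfonate (ring B monobromide, bromine para to the bridging oxygen, formed in the flask in step 4) | CC(=O)Oc1c(Br)cc(Br)cc1Oc1ccc(Br)cc1OS(C)(=O)=O | intermediate
10 | 2-[2-(acetyloxy)-3,5-dibromophenoxy]-3,5-dibromophenyl methanesulfonate | CC(=O)Oc1c(Br)cc(Br)cc1Oc1c(Br)cc(Br)cc1OS(C)(=O)=O | intermediate
11 | iodomethane | CI | starting material
12 | 3,5-dibromo-2-(3,5-dibromo-2-hydroxyphenoxy)phenyl methanesulfonate (formed in the flask in step 5 as its potassium phenoxide) | CS(=O)(=O)Oc1cc(Br)cc(Br)c1Oc1cc(Br)cc(Br)c1O | intermediate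
13 | 3,5-dibromo-2-(3,5-dibromo-2-methoxyphenoxy)phenyl methanesulfonate | COc1c(Br)cc(Br)cc1Oc1c(Br)cc(Br)cc1OS(C)(=O)=O | intermediate
14 | 3,5-dibromo-2-(3,5-dibromo-2-methoxyphenoxy)phenol | COc1c(Br)cc(Br)cc1Oc1c(O)cc(Br)cc1Br | target

Total step count: 6
Longest linear sequence: 6 steps (1 to 14)

**Three steps most likely to fail**

1. Step 4. Once the position of ring B para to the bridging oxygen is brominated, the remaining ortho position is meta both to that bromine and to the sulfonate oxygen, and attack there needs the bridging oxygen to conjugate with ring B next to the mesylate. The second bromination may therefore be diverted to one of the two open positions of ring A or to position 4 of ring B, or may stall and then over-run.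
Fallback (all four bromines are fixed before the ether bond is made): it sets out from iodomethane 11 and rejoins the route at target 14. Purchased 3,5-dibromo-2-hydroxybenzaldehyde (O=Cc1cc(Br)cc(Br)c1O) would be O-methylated with 11 (K2CO3, DMF) to 3,5-dibromo-2-methoxybenzaldehyde F1. Baeyer–Villiger oxidation (mCPBA, CH2Cl2) would give 3,5-dibromo-2-methoxyphenyl formate F2, whose methanolysis (K2CO3, MeOH) would give 3,5-dibromo-2-methoxyphenol F3, which is ring A complete. SNAr of the phenoxide of F3 on purchased 3,5-dibromo-2-fluorobenzaldehyde (O=Cc1cc(Br)cc(Br)c1F; K2CO3, DMAc, 110 °C), the fluoride being activated by the ortho formyl group, would give 3,5-dibromo-2-(3,5-dibromo-2-methoxyphenoxy)benzaldehyde F4. A second Baeyer–Villiger oxidation would give 3,5-dibromo-2-(3,5-dibromo-2-methoxyphenoxy)phenyl formate F5, and methanolysis of F5 would give 14 directly.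

2. Step 1. The second hydroxyl may be sulfonylated at a rate close to that of the first, so that the mono-mesylate is diluted by unreacted diol and bis-mesylate and the material throughput becomes poor.
Fallback (the two rings are made different before the ether bond exists): it sets out from methanesulfonyl chloride 2 and rejoins the route at 3. Ullmann coupling of purchased 2-(benzyloxy)phenol (Oc1ccccc1OCc1ccccc1) with 2-iodoanisole (COc1ccccc1I) using CuI, picolinic acid and K3PO4 in DMSO at 90 °C would give 1-(benzyloxy)-2-(2-methoxyphenoxy)benzene F6. Hydrogenolysis (H2, Pd on carbon, EtOAc) would give 2-(2-methoxyphenoxy)phenol F7, and mesylation with 2 and Et3N would give 2-(2-methoxyphenoxy)phenyl methanesulfonate F8. Demethylation with BBr3 (CH2Cl2, −78 to 0 °C), to which the aryl mesylate is stable, would give 3.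

3. Step 5. While the ring A phenoxide is free, the mesyl group may be lost to methoxide or transferred from the ring B oxygen to the ring A oxygen, and methylation of a phenoxide flanked by bromine and a 2,6-disubstituted aryloxy group may be slow enough to let this happen.
Fallback (no free phenoxide is left standing beside the mesylate): it sets out from 10 and rejoins the route at 13. Acid-catalysed methanolysis of the acetate (HCl in MeOH, rt) would give phenol 12, isolated this time, which would be methylated under non-basic conditions with Me3SiCHN2 in toluene/MeOH to give 13.

**Further compounds**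

F1 | step 4 | 3,5-dibromo-2-methoxybenzaldehyde | COc1c(Br)cc(Br)cc1C=O
F2 | step 4 | 3,5-dibromo-2-methoxyphenyl formate | COc1c(Br)cc(Br)cc1OC=O
F3 | step 4 | 3,5-dibromo-2-methoxyphenol | COc1c(Br)cc(Br)cc1O
F4 | step 4 | 3,5-dibromo-2-(3,5-dibromo-2-methoxyphenoxy)benzaldehyde | COc1c(Br)cc(Br)cc1Oc1c(Br)cc(Br)cc1C=O
F5 | step 4 | 3,5-dibromo-2-(3,5-dibromo-2-methoxyphenoxy)phenyl formate | COc1c(Br)cc(Br)cc1Oc1c(Br)cc(Br)cc1OC=O
F6 | step 1 | 1-(benzyloxy)-2-(2-methoxyphenoxy)benzene | COc1ccccc1Oc1ccccc1OCc1ccccc1
F7 | step 1 | 2-(2-methoxyphenoxy)phenol | COc1ccccc1Oc1ccccc1O
F8 | step 1 | 2-(2-methoxyphenoxy)phenyl methanesulfonate | COc1ccccc1Oc1ccccc1OS(C)(=O)=O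
F0 | step 5 | none | none
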